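Its constants were chosen freely, and the outcome is calculated.

I decided to answer your request for a quick number, and your hunch that heat wins, by counting reagent lifetimes.

in all of them: starting material 0.050 M; reagent 0.0600 M; precatalyst 2.5 mM; time 2.0 min

|  | temperature | remark |
|---|---|---|
| blue | 20 °C |  |
| teal |  | at 20 °C until 1.0 min, from then on at 60 °C |
| red | 60 °C |  |
| amber | 40 °C |  |

    reagent + free catalyst ⇌ catalyst intermediate A (K1 = 24 M⁻¹, k1 = 3.8 M⁻¹ s⁻¹, Ea1 = 58.0 kJ mol⁻¹, ΔH1 = −24.0 kJ mol⁻¹)
    starting material + catalyst intermediate A → catalyst intermediate B (k2 = 200 M⁻¹ s⁻¹, Ea2 = 48.0 kJ mol⁻¹)
    catalyst intermediate B → catalyst intermediate C (k3 = 0.17 s⁻¹, Ea3 = 82.0 kJ mol⁻¹)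
    catalyst intermediate C → free catalyst + target (k4 = 0.19 s⁻¹, Ea4 = 75.0 kJ mol⁻¹)
    reagent + free catalyst + target → free catalyst + over-reaction product (k5 = 54 M⁻² s⁻¹, Ea5 = 47.0 kJ mol⁻¹)
    precatalyst → free catalyst (k6 = 0.048 s⁻¹, Ea6 = 91.0 kJ mol⁻¹)
    2 catalyst intermediate A → spent catalyst (k7 = 10 M⁻¹ s⁻¹, Ea7 = 49.0 kJ mol⁻¹)
    (constants at 40 °C)

- a step written with two of one species runs at k times the square of its concentration and takes two of it each time
- all constants are for 40 °C and move with temperature by the activation energies and enthalpies

1. which flask leads in amount of target, in percent of the starting material charged ("all alike" within 1.5 percentage points) (blue / teal / red / amber / all alike)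
2. how much target is there at the end, in percent of the starting material charged: blue
3. how much target is there at the end, in percent of the starting material charged: teal
4. how much target is there at the end, in percent of the starting material charged: red
5. how much target is there at the end, in percent of the starting material charged: amber

1. I defined the reagent lifetime τ = 1/(k c) as the time in which reagent falls by a factor e, with k the forward rate constant of reagent + free catalyst at the flask's temperature and c the free catalyst, taken as the whole charge: for red, 27.6 s. This is a pseudo-first-order time, so the reagent charge does not enter it.

2. For red, the precatalyst lifetime of 2.56 s is shorter than τ, so I kept c at the charge. I ignored the catalyst held inside the round. For blue, the precatalyst lifetime of 3.77 min is longer than the run, so blue's count below flatters it.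

3. I divided the time by τ at each temperature. Blue got 0.249 lifetimes, amber 1.14, teal 2.30 over its two temperatures, and red 4.34. Red's count is greater than the others, so I backed your hunch and put red ahead.

4. For red, that count leaves 1.30% of the reagent. Each target takes one reagent and each over-reaction product takes 2, while the two together cannot exceed the starting material charged. On that count, target in red stays at or below 81.6%. My reckoning stopped at that ceiling, because it gives no split between target and over-reaction product.

The forecast, which unlike my ceiling gave point values, put blue at 0.7%, amber at 27%, teal at 58% and red at 75%, with red leading, on the ground that “heat wins despite more over-reaction”.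

The simulation gave blue 0.689%, amber 25.7%, teal 58.8% and red 71.2%, with red leading. Red's target stood below my ceiling, and red kept 3.53% of its reagent against my 1.30%.

I then took a neighbour of red charged with 0.024 M of reagent. The reagent charge does not enter τ, and the count again leaves 1.30% of the reagent. That means target plus 2 over-reaction products should reach 47.4% of the starting material. The neighbour flask kept 1.69% of its own reagent charge and held 37.9% target and 4.61% over-reaction product, which sums on that count to 47.1%. Its starting material stood at 57.4%.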